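**Numbering and assumption:** carbons are counted along the seco chain, C1 = lactone carbonyl to C28 = methyl on C27. The SMILES is read as 2S,3R,5S,9S,11S,13R,14R,15R,26R,27R with an all-E C16–C25 pentaene. TBS = tert-butyldimethylsilyl, Ipc = isopinocampheyl.

## Retrosynthetic overview

1. The only ring, the 28-membered lactone, is closed last but one by S→O acyl transfer of C27–OH onto a C1 S-ethyl thioester (the chemical counterpart of thioesterase off-loading of the polyketide chain); global desilylation follows.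
2. The seco-thioester comes from a C19–C20 Stille union of a C1–C19 bromodiene thioester with a C20–C28 trienylstannane that carries C27–OH free.
3. C13–C15 come from a reagent-controlled syn aldol of a C13 ethyl ketone followed by 1,3-anti reduction; C1–C3 come from an auxiliary-controlled syn aldol on a C3 aldehyde, the auxiliary then being exchanged for ethanethiol.
4. The C3–C14 core is made two-directionally: double allylboration of a C5 dialdehyde, monosilylation, double cross-metathesis with an enone, boronate oxa-Michael addition (C11), ozonolysis of the spare enone (C3).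
5. C20–C28 come from syn-crotylboration, cross-metathesis, Takai iodo-olefination and a Stille coupling with a bis-stannylethene.

## Route

**Step 1**
Reactants: 1 glutaraldehyde (pentanedial, freshly distilled)
Product: 3 (4S,8S)-undeca-1,10-diene-4,8-diol, via bis-borinate ester 2 (not isolated)
Conditions: (+)-Ipc2B(allyl) [from (−)-α-pinene] (2.5 equiv), Et2O, −78 °C; then NaOH, H2O2, 0 °C to rt
Reagents that add atoms: (+)-B-allyldiisopinocampheylborane, C=CCB([C@H]1C[C@H]2C[C@@H]([C@@H]1C)C2(C)C)[C@H]1C[C@H]2C[C@@H]([C@@H]1C)C2(C)C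
Why: Brown allylboration through a chair six-membered transition state, in which these Ipc ligands send allyl to the re face of each aldehyde (S at both carbinols, the future C5 and C9), the double addition raising the ee of the C2-symmetric diol at the cost of a little meso isomer that is removed after step 2.

**Step 2**
Reactants: 3 (4S,8S)-undeca-1,10-diene-4,8-diol
Product: 4 (4S,8S)-8-(TBSO)undeca-1,10-dien-4-ol
Conditions: NaH (1.0 equiv), THF, 0 °C; TBSCl (1.0 equiv), rt
Reagents that add atoms: tert-butyldimethylsilyl chloride, CC(C)(C)[Si](C)(C)Cl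
Why: O-silylation of the mono-alkoxide of a C2-symmetric diol, whose two hydroxyls are homotopic, so only one mono-ether can form (statistical; unreacted 3 and bis-ether are recycled).

**Step 3**
Reactants: 4 mono-TBS diene; 5 ethyl vinyl ketone (pent-1-en-3-one)
Product: 6 (4E,7S,11S,13E)-7-(TBSO)-11-hydroxyheptadeca-4,13-diene-3,15-dione
Conditions: second-generation Hoveyda–Grubbs catalyst RuCl2(H2IMes)(=CH-C6H4-2-OiPr) (5 mol%), 5 (6 equiv), CH2Cl2, 40 °C
Reagents that add atoms: none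
Why: Olefin cross-metathesis of both terminal alkenes with an excess of the electron-poor enone is E-selective and tolerates the free hydroxyl; the enone at the OTBS end serves as a masked C3 aldehyde, the other brings in C12–C14 and the C14 methyl.

**Step 4**
Reactants: 6 bis-enone
Product: 8 (4E,7S,11S,13S)-7-(TBSO)-11,13-dihydroxyheptadec-4-ene-3,15-dione, via cyclic phenylboronate 7 (not isolated)
Conditions: PhB(OH)2 (1.3 equiv), cinchona-derived amine–thiourea catalyst (10 mol%, pseudo-enantiomer matched to the C9 carbinol), 4 Å MS, toluene, rt; then pinacol, MeOH, rt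
Reagents that add atoms: phenylboronic acid, OB(O)c1ccccc1
Why: Boronic acid hemiester oxa-Michael addition: the B–OH of the C9 boronate adds to the enone β-carbon through a chair six-membered ring with both substituents equatorial, giving the 9,11-syn diol (11S), while the OTBS-bearing enone has no tether and stays intact.

**Step 5**
Reactants: 8 enone diol
Product: 9 (4E,7S,11S,13S)-7,11,13-tris(TBSO)heptadec-4-ene-3,15-dione
Conditions: TBSCl (3 equiv), imidazole (6 equiv), DMF, rt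
Reagents that add atoms: tert-butyldimethylsilyl chloride, CC(C)(C)[Si](C)(C)Cl
Why: Imidazole-mediated silylation of two unhindered secondary alcohols, mild enough not to enolise the ketones or eliminate the β-oxygen.

**Step 6**
Reactants: 9 tris-TBS enone
Product: 11 (3S,7S,9S)-3,7,9-tris(TBSO)-11-oxotridecanal, via ozonide 10 (not isolated)
Conditions: O3, CH2Cl2, −78 °C; then PPh3, −78 °C to rt
Reagents that add atoms: ozone, [O-][O+]=O
Why: Ozonolysis with reductive work-up cleaves the only C=C, the spare enone, and unveils the C3 aldehyde next to a CH2, so no stereocentre is at risk.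

**Step 7**
Reactants: 12 (4S)-4-benzyl-1,3-thiazolidine-2-thione; 13 butanoyl chloride
Product: 14 1-[(4S)-4-benzyl-2-thioxo-1,3-thiazolidin-3-yl]butan-1-one
Conditions: Et3N, DMAP (5 mol%), CH2Cl2, 0 °C
Reagents that add atoms: none
Why: N-acylation of the thiazolidinethione by the acid chloride.

**Step 8**
Reactants: 14 N-butanoyl thiazolidinethione; 11 aldehyde
Product: 16 (2S,3R,5S,9S,11S)-1-[(4S)-4-benzyl-2-thioxo-1,3-thiazolidin-3-yl]-2-ethyl-3-hydroxy-5,9,11-tris(TBSO)pentadecane-1,13-dione, via chlorotitanium enolate 15 (not isolated)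
Conditions: TiCl4 (1.05 equiv), iPr2NEt (1.1 equiv), N-methylpyrrolidone (1.1 equiv), CH2Cl2, 0 °C; then 11, −78 to 0 °C
Reagents that add atoms: none
Why: Crimmins titanium aldol: the Z-enolate reacts through a non-chelated chair transition state in which the (S)-benzyl auxiliary fixes the Evans-syn (2S,3R) outcome (C2 ethyl and C3 hydroxyl set, C3 anti to C5), and the aldehyde reacts far faster than the C13 ketone.

**Step 9**
Reactants: 16 aldol adduct
Product: 17 S-ethyl (2S,3R,5S,9S,11S)-2-ethyl-3-hydroxy-13-oxo-5,9,11-tris(TBSO)pentadecanethioate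
Conditions: EtSH (10 equiv), imidazole (3 equiv), CH2Cl2, rt
Reagents that add atoms: ethanethiol, CCS
Why: Acyl substitution of the activated N-acyl thiazolidinethione by the thiol gives the robust S-ethyl thioester without touching C2 or C3; the auxiliary is recovered.

**Step 10**
Reactants: 18 glutaconaldehyde potassium salt
Product: 19 (2E,4E)-5-bromopenta-2,4-dienal
Conditions: PPh3, Br2, CH2Cl2, 0 °C to rt
Reagents that add atoms: bromine, BrBr (delivered as dibromotriphenylphosphorane)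
Why: Deoxybromination of the dienolate oxygen by Ph3PBr2 (addition–elimination), giving the thermodynamically preferred E,E bromodienal.

**Step 11**
Reactants: 17 keto thioester; 19 bromodienal
Product: 22 S-ethyl (2S,3R,5S,9S,11S,14S,15R,16E,18E)-19-bromo-2-ethyl-3,15-dihydroxy-14-methyl-13-oxo-5,9,11-tris(TBSO)nonadeca-16,18-dienethioate, via Z-enolborinate 20 (not isolated), via boron aldolate 21 (not isolated)
Conditions: (−)-Ipc2BOTf [from (+)-α-pinene] (2.5 equiv), iPr2NEt (3.5 equiv), CH2Cl2, −78 °C; 19 (1.5 equiv), −78 to −20 °C; then H2O2, MeOH, pH 7 buffer, 0 °C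
Reagents that add atoms: none
Why: Paterson boron aldol: one equivalent of reagent caps C3–OH, the ketone enolises on the less hindered ethyl side to the Z-enolborinate, the chair transition state gives the 14,15-syn adduct, and these Ipc ligands direct attack to the si face of the aldehyde (15R; C14 is labelled S here only because the C13 ketone outranks C15).

**Step 12**
Reactants: 22 β-hydroxy ketone
Product: 23 S-ethyl (2S,3R,5S,9S,11R,13R,14R,15R,16E,18E)-19-bromo-2-ethyl-3,13,15-trihydroxy-14-methyl-5,9,11-tris(TBSO)nonadeca-16,18-dienethioate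
Conditions: Me4NBH(OAc)3 (8 equiv), MeCN/AcOH (1:1), −30 °C
Reagents that add atoms: none
Why: Evans–Saksena reduction: C15–OH exchanges onto boron and delivers hydride intramolecularly through a chair transition state, giving the 13,15-anti diol (13R), and the thioester and bromodiene are inert (the 11R label is a priority change only, not an inversion).

**Step 13**
Reactants: 23 triol
Product: 24 S-ethyl (2S,3R,5S,9S,11S,13R,14R,15R,16E,18E)-19-bromo-2-ethyl-14-methyl-3,5,9,11,13,15-hexakis(TBSO)nonadeca-16,18-dienethioate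
Conditions: TBSOTf (5 equiv), 2,6-lutidine (8 equiv), CH2Cl2, −78 to 0 °C
Reagents that add atoms: tert-butyldimethylsilyl trifluoromethanesulfonate, CC(C)(C)[Si](C)(C)OS(=O)(=O)C(F)(F)F
Why: Silyl triflate with a hindered pyridine base silylates all three remaining hydroxyls (C3, C13, C15) in one operation without enolising the thioester.

**Step 14**
Reactants: 25 acetaldehyde; 26 (Z)-but-2-ene
Product: 30 (2R,3R)-3-methylpent-4-en-2-ol, via (Z)-crotylpotassium 27 (not isolated), via (Z)-crotyldiisopinocampheylborane 28 (not isolated), via borinate ester 29 (not isolated)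
Conditions: 26, KOtBu, n-BuLi, THF, −78 to −45 °C; (−)-Ipc2BOMe [from (+)-α-pinene], −78 °C; BF3·OEt2; 25, −78 °C; then NaOH, H2O2
Reagents that add atoms: none
Why: Brown crotylboration: the Z-crotylborane gives the syn adduct through a chair transition state and these Ipc ligands direct attack to the si face of acetaldehyde, setting C26 (R) and C27 (R).

**Step 15**
Reactants: 30 alkenol; 31 crotonaldehyde ((E)-but-2-enal)
Product: 32 (2E,4R,5R)-5-hydroxy-4-methylhex-2-enal
Conditions: second-generation Hoveyda–Grubbs catalyst RuCl2(H2IMes)(=CH-C6H4-2-OiPr) (5 mol%), 31 (5 equiv), CH2Cl2, 40 °C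
Reagents that add atoms: none
Why: Cross-metathesis of the terminal alkene with an excess of the enal is E-selective and tolerates the free C27 hydroxyl.

**Step 16**
Reactants: 32 enal
Product: 33 (2R,3R,4E,6E)-7-iodo-3-methylhepta-4,6-dien-2-ol
Conditions: CrCl2 (8 equiv), CHI3 (3 equiv), THF/1,4-dioxane (1:6), 0 °C to rt, dark
Reagents that add atoms: iodoform, IC(I)I
Why: Takai iodo-olefination of the aldehyde through a geminal dichromium species gives the E-alkenyl iodide and does not affect the remote carbinol centres.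

**Step 17**
Reactants: 33 dienyl iodide; 34 (E)-1,2-bis(tributylstannyl)ethene
Product: 35 (2R,3R,4E,6E,8E)-3-methyl-9-(tributylstannyl)nona-4,6,8-trien-2-ol
Conditions: PdCl2(MeCN)2 (5 mol%), 34 (3 equiv), DMF, rt, dark
Reagents that add atoms: none
Why: Stille coupling with retention of alkene geometry; the excess of bis-stannane restricts the reaction to mono-coupling and leaves the second tin as the handle.

**Step 18**
Reactants: 24 bromodiene thioester; 35 trienylstannane
Product: 36 S-ethyl (2S,3R,5S,9S,11S,13R,14R,15R,16E,18E,20E,22E,24E,26R,27R)-2-ethyl-27-hydroxy-14,26-dimethyl-3,5,9,11,13,15-hexakis(TBSO)octacosa-16,18,20,22,24-pentaenethioate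
Conditions: Pd2(dba)3 (5 mol%), AsPh3 (40 mol%), N-methylpyrrolidone, 45 °C, dark
Reagents that add atoms: none
Why: Stille coupling at C19–C20 with retention at both partners builds the all-E pentaene under neutral, copper-free conditions that leave the thioester and the free C27–OH alone.

**Step 19**
Reactants: 36 seco hydroxy thioester
Product: 37 (3S,4R,6S,10S,12S,14R,15R,16R,17E,19E,21E,23E,25E,27R,28R)-3-ethyl-15,27,28-trimethyl-4,6,10,12,14,16-hexakis(TBSO)-1-oxacyclooctacosa-17,19,21,23,25-pentaen-2-one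
Conditions: AgOCOCF3 (6 equiv), Na2HPO4 (12 equiv), toluene, 0.5 mM (syringe-pump addition of 36), 50 °C, dark
Reagents that add atoms: none
Why: Masamune-type thioester macrolactonization: the thiophilic silver salt activates the S-ethyl thioester toward the single free hydroxyl (C27–OH), the same S→O acyl transfer by which a thioesterase releases a macrolide, with high dilution favouring the 28-membered ring and no stereocentre involved.

**Step 20**
Reactants: 37 hexakis-TBS macrolactone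
Product: 38 CNP0382847.1, (3S,4R,6S,10S,12S,14R,15R,16R,17E,19E,21E,23E,25E,27R,28R)-3-ethyl-4,6,10,12,14,16-hexahydroxy-15,27,28-trimethyl-1-oxacyclooctacosa-17,19,21,23,25-pentaen-2-one
Conditions: HF·pyridine, pyridine, THF, 0 °C to rt, 48–72 h
Reagents that add atoms: none
Why: Buffered fluoride cleaves all six silyl ethers without acid strong enough to ionise the allylic C15 carbinol, isomerise the pentaene or open the β-hydroxy lactone.

## Compound list

1 | glutaraldehyde (pentanedial) | O=CCCCC=O | starting material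
2 | bis(diisopinocampheylborinate) ester of 3 | C=CC[C@@H](OB([C@H]1C[C@H]2C[C@@H]([C@@H]1C)C2(C)C)[C@H]1C[C@H]2C[C@@H]([C@@H]1C)C2(C)C)CCC[C@H](OB([C@H]1C[C@H]2C[C@@H]([C@@H]1C)C2(C)C)[C@H]1C[C@H]2C[C@@H]([C@@H]1C)C2(C)C)CC=C | intermediate
3 | (4S,8S)-undeca-1,10-diene-4,8-diol | C=CC[C@@H](O)CCC[C@H](O)CC=C | intermediate
4 | (4S,8S)-8-(TBSO)undeca-1,10-dien-4-ol | C=CC[C@@H](O[Si](C)(C)C(C)(C)C)CCC[C@H](O)CC=C | intermediate
5 | ethyl vinyl ketone (pent-1-en-3-one) | CCC(=O)C=C | starting material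
6 | (4E,7S,11S,13E)-7-(TBSO)-11-hydroxyheptadeca-4,13-diene-3,15-dione | CCC(=O)/C=C/C[C@@H](O[Si](C)(C)C(C)(C)C)CCC[C@H](O)C/C=C/C(=O)CC | intermediate
7 | (4E,7S)-7-(TBSO)-10-[(4S,6S)-6-(2-oxobutyl)-2-phenyl-1,3,2-dioxaborinan-4-yl]dec-4-en-3-one | CCC(=O)/C=C/C[C@@H](O[Si](C)(C)C(C)(C)C)CCC[C@H]1C[C@@H](CC(=O)CC)OB(c2ccccc2)O1 | intermediate
8 | (4E,7S,11S,13S)-7-(TBSO)-11,13-dihydroxyheptadec-4-ene-3,15-dione | CCC(=O)/C=C/C[C@@H](O[Si](C)(C)C(C)(C)C)CCC[C@H](O)C[C@H](O)CC(=O)CC | intermediate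
9 | (4E,7S,11S,13S)-7,11,13-tris(TBSO)heptadec-4-ene-3,15-dione | CCC(=O)/C=C/C[C@@H](O[Si](C)(C)C(C)(C)C)CCC[C@H](O[Si](C)(C)C(C)(C)C)C[C@H](O[Si](C)(C)C(C)(C)C)CC(=O)CC | intermediate
10 | ozonide of 9: 1-{5-[(2S,6S,8S)-10-oxo-2,6,8-tris(TBSO)dodecyl]-1,2,4-trioxolan-3-yl}propan-1-one (mixture at the two trioxolane carbons) | CCC(=O)C1OC(OO1)C[C@@H](O[Si](C)(C)C(C)(C)C)CCC[C@H](O[Si](C)(C)C(C)(C)C)C[C@H](O[Si](C)(C)C(C)(C)C)CC(=O)CC | intermediate
11 | (3S,7S,9S)-3,7,9-tris(TBSO)-11-oxotridecanal | O=CC[C@@H](O[Si](C)(C)C(C)(C)C)CCC[C@H](O[Si](C)(C)C(C)(C)C)C[C@H](O[Si](C)(C)C(C)(C)C)CC(=O)CC | intermediate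
12 | (4S)-4-benzyl-1,3-thiazolidine-2-thione | S=C1N[C@@H](Cc2ccccc2)CS1 | starting material
13 | butanoyl chloride | CCCC(=O)Cl | starting material
14 | 1-[(4S)-4-benzyl-2-thioxo-1,3-thiazolidin-3-yl]butan-1-one | CCCC(=O)N1[C@@H](Cc2ccccc2)CSC1=S | intermediate
15 | trichlorotitanium (Z)-enolate of 14 | CC/C=C(\O[Ti](Cl)(Cl)Cl)N1[C@@H](Cc2ccccc2)CSC1=S | intermediate
16 | (2S,3R,5S,9S,11S)-1-[(4S)-4-benzyl-2-thioxo-1,3-thiazolidin-3-yl]-2-ethyl-3-hydroxy-5,9,11-tris(TBSO)pentadecane-1,13-dione | S=C1SC[C@H](Cc2ccccc2)N1C(=O)[C@@H](CC)[C@H](O)C[C@@H](O[Si](C)(C)C(C)(C)C)CCC[C@H](O[Si](C)(C)C(C)(C)C)C[C@H](O[Si](C)(C)C(C)(C)C)CC(=O)CC | intermediate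
17 | S-ethyl (2S,3R,5S,9S,11S)-2-ethyl-3-hydroxy-13-oxo-5,9,11-tris(TBSO)pentadecanethioate | CCSC(=O)[C@@H](CC)[C@H](O)C[C@@H](O[Si](C)(C)C(C)(C)C)CCC[C@H](O[Si](C)(C)C(C)(C)C)C[C@H](O[Si](C)(C)C(C)(C)C)CC(=O)CC | intermediate
18 | glutaconaldehyde potassium salt, potassium (1E,3E)-5-oxopenta-1,3-dien-1-olate | [K+].[O-]/C=C/C=C/C=O | starting material
19 | (2E,4E)-5-bromopenta-2,4-dienal | O=C/C=C/C=C/Br | intermediate
20 | C13 (Z)-enol diisopinocampheylborinate of 17, C3–OH capped as diisopinocampheylborinate | CCSC(=O)[C@@H](CC)[C@H](OB([C@@H]1C[C@@H]2C[C@H]([C@H]1C)C2(C)C)[C@@H]1C[C@@H]2C[C@H]([C@H]1C)C2(C)C)C[C@@H](O[Si](C)(C)C(C)(C)C)CCC[C@H](O[Si](C)(C)C(C)(C)C)C[C@H](O[Si](C)(C)C(C)(C)C)C/C(OB([C@@H]1C[C@@H]2C[C@H]([C@H]1C)C2(C)C)[C@@H]1C[C@@H]2C[C@H]([C@H]1C)C2(C)C)=C/C | intermediate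
21 | 3,15-bis-O-(diisopinocampheylboryl) derivative of 22 (boron aldolate) | CCSC(=O)[C@@H](CC)[C@H](OB([C@@H]1C[C@@H]2C[C@H]([C@H]1C)C2(C)C)[C@@H]1C[C@@H]2C[C@H]([C@H]1C)C2(C)C)C[C@@H](O[Si](C)(C)C(C)(C)C)CCC[C@H](O[Si](C)(C)C(C)(C)C)C[C@H](O[Si](C)(C)C(C)(C)C)CC(=O)[C@@H](C)[C@H](OB([C@@H]1C[C@@H]2C[C@H]([C@H]1C)C2(C)C)[C@@H]1C[C@@H]2C[C@H]([C@H]1C)C2(C)C)/C=C/C=C/Br | intermediate
22 | S-ethyl (2S,3R,5S,9S,11S,14S,15R,16E,18E)-19-bromo-2-ethyl-3,15-dihydroxy-14-methyl-13-oxo-5,9,11-tris(TBSO)nonadeca-16,18-dienethioate | CCSC(=O)[C@@H](CC)[C@H](O)C[C@@H](O[Si](C)(C)C(C)(C)C)CCC[C@H](O[Si](C)(C)C(C)(C)C)C[C@H](O[Si](C)(C)C(C)(C)C)CC(=O)[C@@H](C)[C@H](O)/C=C/C=C/Br | intermediate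
23 | S-ethyl (2S,3R,5S,9S,11R,13R,14R,15R,16E,18E)-19-bromo-2-ethyl-3,13,15-trihydroxy-14-methyl-5,9,11-tris(TBSO)nonadeca-16,18-dienethioate | CCSC(=O)[C@@H](CC)[C@H](O)C[C@@H](O[Si](C)(C)C(C)(C)C)CCC[C@H](O[Si](C)(C)C(C)(C)C)C[C@H](O[Si](C)(C)C(C)(C)C)C[C@@H](O)[C@@H](C)[C@H](O)/C=C/C=C/Br | intermediate
24 | S-ethyl (2S,3R,5S,9S,11S,13R,14R,15R,16E,18E)-19-bromo-2-ethyl-14-methyl-3,5,9,11,13,15-hexakis(TBSO)nonadeca-16,18-dienethioate | CCSC(=O)[C@@H](CC)[C@H](O[Si](C)(C)C(C)(C)C)C[C@@H](O[Si](C)(C)C(C)(C)C)CCC[C@H](O[Si](C)(C)C(C)(C)C)C[C@H](O[Si](C)(C)C(C)(C)C)C[C@@H](O[Si](C)(C)C(C)(C)C)[C@@H](C)[C@H](O[Si](C)(C)C(C)(C)C)/C=C/C=C/Br | intermediate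
25 | acetaldehyde | CC=O | starting material
26 | (Z)-but-2-ene | C/C=C\C | starting material
27 | (Z)-crotylpotassium | C/C=C\[CH2-].[K+] | intermediate
28 | (Z)-crotyldiisopinocampheylborane, Ipc from (+)-α-pinene | C/C=C\CB([C@@H]1C[C@@H]2C[C@H]([C@H]1C)C2(C)C)[C@@H]1C[C@@H]2C[C@H]([C@H]1C)C2(C)C | intermediate
29 | (2R,3R)-3-methylpent-4-en-2-yl diisopinocampheylborinate | C=C[C@@H](C)[C@@H](C)OB([C@@H]1C[C@@H]2C[C@H]([C@H]1C)C2(C)C)[C@@H]1C[C@@H]2C[C@H]([C@H]1C)C2(C)C | intermediate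
30 | (2R,3R)-3-methylpent-4-en-2-ol | C=C[C@@H](C)[C@@H](C)O | intermediate
31 | crotonaldehyde, (E)-but-2-enal | C/C=C/C=O | starting material
32 | (2E,4R,5R)-5-hydroxy-4-methylhex-2-enal | O=C/C=C/[C@@H](C)[C@@H](C)O | intermediate
33 | (2R,3R,4E,6E)-7-iodo-3-methylhepta-4,6-dien-2-ol | I/C=C/C=C/[C@@H](C)[C@@H](C)O | intermediate
34 | (E)-1,2-bis(tributylstannyl)ethene | CCCC[Sn](CCCC)(CCCC)/C=C/[Sn](CCCC)(CCCC)CCCC | starting material
35 | (2R,3R,4E,6E,8E)-3-methyl-9-(tributylstannyl)nona-4,6,8-trien-2-ol | CCCC[Sn](CCCC)(CCCC)/C=C/C=C/C=C/[C@@H](C)[C@@H](C)O | intermediate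
36 | S-ethyl (2S,3R,5S,9S,11S,13R,14R,15R,16E,18E,20E,22E,24E,26R,27R)-2-ethyl-27-hydroxy-14,26-dimethyl-3,5,9,11,13,15-hexakis(TBSO)octacosa-16,18,20,22,24-pentaenethioate | CCSC(=O)[C@@H](CC)[C@H](O[Si](C)(C)C(C)(C)C)C[C@@H](O[Si](C)(C)C(C)(C)C)CCC[C@H](O[Si](C)(C)C(C)(C)C)C[C@H](O[Si](C)(C)C(C)(C)C)C[C@@H](O[Si](C)(C)C(C)(C)C)[C@@H](C)[C@H](O[Si](C)(C)C(C)(C)C)/C=C/C=C/C=C/C=C/C=C/[C@@H](C)[C@@H](C)O | intermediate
37 | (3S,4R,6S,10S,12S,14R,15R,16R,17E,19E,21E,23E,25E,27R,28R)-3-ethyl-15,27,28-trimethyl-4,6,10,12,14,16-hexakis(TBSO)-1-oxacyclooctacosa-17,19,21,23,25-pentaen-2-one | CC[C@@H]1C(=O)O[C@H](C)[C@H](C)/C=C/C=C/C=C/C=C/C=C/[C@@H](O[Si](C)(C)C(C)(C)C)[C@H](C)[C@H](O[Si](C)(C)C(C)(C)C)C[C@@H](O[Si](C)(C)C(C)(C)C)C[C@@H](O[Si](C)(C)C(C)(C)C)CCC[C@H](O[Si](C)(C)C(C)(C)C)C[C@H]1O[Si](C)(C)C(C)(C)C | intermediate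
38 | CNP0382847.1, (3S,4R,6S,10S,12S,14R,15R,16R,17E,19E,21E,23E,25E,27R,28R)-3-ethyl-4,6,10,12,14,16-hexahydroxy-15,27,28-trimethyl-1-oxacyclooctacosa-17,19,21,23,25-pentaen-2-one | CC[C@@H]1C(=O)O[C@H](C)[C@H](C)/C=C/C=C/C=C/C=C/C=C/[C@@H](O)[C@H](C)[C@H](O)C[C@@H](O)C[C@@H](O)CCC[C@H](O)C[C@H]1O | target

## Step count and risks

Total: 20 steps. Longest linear sequence: 14 steps from glutaraldehyde (steps 1–6, 8, 9, 11–13, 18–20).

Most likely to fail, first: step 19. The hindered C27 alcohol must attack a hindered, α-branched thioester at high dilution in the presence of a silver salt and an unprotected pentaene. The fallback sets out from 36 and comes back at 37. The thioester is hydrolysed (AgNO3, 2,6-lutidine, THF/H2O, rt) to the seco acid F1, which is cyclised as its mixed anhydride by the Shiina method (2-methyl-6-nitrobenzoic anhydride, DMAP, toluene, high dilution, rt).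

Second: step 11. The facial selectivity rests on the chiral boron reagent alone, next to a free β-hydroxy thioester and a remote β-silyloxy group. The fallback sets out from 17 and comes back at 22. Compound 17 is converted with LiN(SiMe3)2, Me3SiCl and Et3N in THF at −78 °C into the 3-O-trimethylsilyl C13 (Z)-trimethylsilyl enol ether F2. F2 is added to 19 in a Mukaiyama aldol catalysed by a tartaric-acid-derived acyloxyborane (20 mol%, EtCN, −78 °C; open transition state, syn-selective whatever the enol ether geometry, the tartrate antipode chosen for si-face attack). Work-up with 1 M HCl in THF removes both trimethylsilyl groups.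

Third: step 4. The diastereoselectivity of the boronate oxa-Michael addition on a chiral secondary carbinol depends on catalyst matching. The fallback sets out from 6 and comes back at 8. The Evans hemiacetal/oxa-Michael reaction (PhCHO, KOtBu, THF, 0 °C) gives, under thermodynamic control, the all-equatorial syn-benzylidene acetal F3, and AcOH/H2O (4:1) at 35 °C then releases the diol.

## Further compounds

F1 | step 19 | (2S,3R,5S,9S,11S,13R,14R,15R,16E,18E,20E,22E,24E,26R,27R)-2-ethyl-27-hydroxy-14,26-dimethyl-3,5,9,11,13,15-hexakis(TBSO)octacosa-16,18,20,22,24-pentaenoic acid | OC(=O)[C@@H](CC)[C@H](O[Si](C)(C)C(C)(C)C)C[C@@H](O[Si](C)(C)C(C)(C)C)CCC[C@H](O[Si](C)(C)C(C)(C)C)C[C@H](O[Si](C)(C)C(C)(C)C)C[C@@H](O[Si](C)(C)C(C)(C)C)[C@@H](C)[C@H](O[Si](C)(C)C(C)(C)C)/C=C/C=C/C=C/C=C/C=C/[C@@H](C)[C@@H](C)O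
F2 | step 11 | S-ethyl (2S,3R,5S,9S,11S,13Z)-2-ethyl-5,9,11-tris(TBSO)-3,13-bis(trimethylsilyloxy)pentadec-13-enethioate | CCSC(=O)[C@@H](CC)[C@H](O[Si](C)(C)C)C[C@@H](O[Si](C)(C)C(C)(C)C)CCC[C@H](O[Si](C)(C)C(C)(C)C)C[C@H](O[Si](C)(C)C(C)(C)C)C/C(O[Si](C)(C)C)=C/C
F3 | step 4 | (4E,7S)-7-(TBSO)-10-[(2S,4S,6S)-6-(2-oxobutyl)-2-phenyl-1,3-dioxan-4-yl]dec-4-en-3-one | CCC(=O)/C=C/C[C@@H](O[Si](C)(C)C(C)(C)C)CCC[C@H]1C[C@@H](CC(=O)CC)O[C@@H](c2ccccc2)O1
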